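**Retrosynthetic overview**
1. Target 33 ⇐ its 15-O-TBDPS ether 32 ⇐ macrocyclic α'-hydroxy ynone 31; the 3(2H)-furanone is closed last by a gold-catalysed 5-endo-dig O-cyclisation.
2. Ten-membered carbocycle ⇐ open-chain iodoalkyne aldehyde 28 by intramolecular CrCl2/NiCl2 alkynylation (C1–C2).
3. Key fragment union at C7–C8: zinc Barbier allylation of aldehyde 21 (fragment B) with bromomethyl butenolide 14 (fragment A). It gives the α-methylene-γ-lactone and sets C7 and C8 from C6; the tiglate is added directly afterwards.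
4. Fragment A ⇐ but-2-yne-1,4-diol (NaAlH2(OCH2CH2OCH3)2/I2, Sonogashira), asymmetric alkynylation (C6), Pd carbonylative lactonisation. Fragment B ⇐ methallyl alcohol (Sharpless epoxidation sets C10).
5. Ring order: butenolide (becomes the lactone) → carbocycle → furanone.

Assumption: atom labels C1–C15 follow germacrane numbering of the target (C6 lactone carbinol, C7 ring-fusion carbon, C8 tiglate carbinol, C10 quaternary furanone carbon, C15 hydroxymethyl); the target is (6R,7R,8S,10R), as in the given SMILES.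

**Route**

Step 1
Reactants: 1 but-2-yne-1,4-diol
Product: 2 4-[tert-butyl(diphenyl)silyl]oxybut-2-yn-1-ol
Conditions: NaH (1.0 equiv), THF, 0 °C; then tert-butyl(chloro)diphenylsilane (1.0 equiv), rt; diol 1 in threefold excess
Reagents that add atoms: tert-butyl(chloro)diphenylsilane, CC(C)(C)[Si](Cl)(c1ccccc1)c1ccccc1
Why: Silyl ether formation on the monosodium alkoxide of a symmetrical diol used in excess gives clean monoprotection of the future C15 oxygen.

Step 2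
Reactants: 2 4-[tert-butyl(diphenyl)silyl]oxybut-2-yn-1-ol
Product: 4 (Z)-4-[tert-butyl(diphenyl)silyl]oxy-3-iodobut-2-en-1-ol, via cyclic vinylalanate 3 (not isolated)
Conditions: NaAlH2(OCH2CH2OCH3)2 (1.5 equiv), THF, 0 °C; then I2, −78 → 0 °C
Reagents that add atoms: iodine, II
Why: Hydroxyl-directed trans-hydroalumination of the propargylic alcohol puts aluminium on the distal carbon cis to the carbinol, and iodinolysis with retention fixes the C4=C5 geometry (iodine cis to the future C6).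

Step 3
Reactants: 4 (Z)-4-[tert-butyl(diphenyl)silyl]oxy-3-iodobut-2-en-1-ol, 5 ethynyl(trimethyl)silane
Product: 6 (E)-3-{[tert-butyl(diphenyl)silyl]oxymethyl}-5-(trimethylsilyl)pent-2-en-4-yn-1-ol
Conditions: Pd(PPh3)2Cl2 (3 mol %), CuI (6 mol %), Et3N, THF, rt
Reagents that add atoms: none
Why: Sonogashira coupling of a vinyl iodide proceeds with retention of alkene geometry, so the alkyne (C3, C2) ends up cis to the future C6.

Step 4
Reactants: 6 (E)-3-{[tert-butyl(diphenyl)silyl]oxymethyl}-5-(trimethylsilyl)pent-2-en-4-yn-1-ol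
Product: 7 (E)-3-{[tert-butyl(diphenyl)silyl]oxymethyl}-5-(trimethylsilyl)pent-2-en-4-ynal
Conditions: Dess–Martin periodinane, CH2Cl2, 0 °C → rt
Reagents that add atoms: none
Why: Dess–Martin oxidation of the allylic alcohol is mild and non-basic, so the enal geometry is not scrambled.

Step 5
Reactants: 7 (E)-3-{[tert-butyl(diphenyl)silyl]oxymethyl}-5-(trimethylsilyl)pent-2-en-4-ynal, 8 tert-butyl(dimethyl)(prop-2-yn-1-yloxy)silane
Product: 9 (4R,5E)-1-[tert-butyl(dimethyl)silyl]oxy-6-{[tert-butyl(diphenyl)silyl]oxymethyl}-8-(trimethylsilyl)octa-5-en-2,7-diyn-4-ol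
Conditions: (S,S)-ProPhenol [2,6-bis{[(S)-2-(hydroxydiphenylmethyl)pyrrolidin-1-yl]methyl}-4-methylphenol] (20 mol %), Ph3P=O (40 mol %), Me2Zn (3 equiv), 8 (3 equiv), toluene, 0 °C
Reagents that add atoms: none
Why: Catalytic asymmetric alkynylation (zinc alkynylide addition under a dinuclear zinc–ProPhenol catalyst) sets C6 (R) by Si-face delivery to the enal; the (S,S) ligand is assigned from the usual model for this catalyst and must be confirmed by Mosher ester analysis, the antipodal ligand being used if the sense is reversed.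

Step 6
Reactants: 9 (4R,5E)-1-[tert-butyl(dimethyl)silyl]oxy-6-{[tert-butyl(diphenyl)silyl]oxymethyl}-8-(trimethylsilyl)octa-5-en-2,7-diyn-4-ol
Product: 11 (2Z,4R,5E)-1-[tert-butyl(dimethyl)silyl]oxy-6-{[tert-butyl(diphenyl)silyl]oxymethyl}-2-iodo-8-(trimethylsilyl)octa-2,5-dien-7-yn-4-ol, via cyclic vinylalanate 10 (not isolated)
Conditions: NaAlH2(OCH2CH2OCH3)2 (2 equiv), THF, −20 → 0 °C; then I2, −78 °C
Reagents that add atoms: iodine, II
Why: The same hydroxyl-directed trans-hydroalumination/iodinolysis acts only on the propargylic alkyne at low temperature and gives the Z-iodoalkene with iodine on C11, cis to C6 as lactonisation requires; C6 is untouched.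

Step 7
Reactants: 11 (2Z,4R,5E)-1-[tert-butyl(dimethyl)silyl]oxy-6-{[tert-butyl(diphenyl)silyl]oxymethyl}-2-iodo-8-(trimethylsilyl)octa-2,5-dien-7-yn-4-ol
Product: 12 (5R)-3-{[tert-butyl(dimethyl)silyl]oxymethyl}-5-[(1E)-2-{[tert-butyl(diphenyl)silyl]oxymethyl}-4-(trimethylsilyl)but-1-en-3-yn-1-yl]furan-2(5H)-one
Conditions: Pd(PPh3)4 (5 mol %), CO (1 atm), K2CO3, THF, rt
Reagents that add atoms: carbon monoxide, [C-]#[O+]
Why: Palladium-catalysed carbonylative lactonisation (oxidative addition, CO insertion, capture of the acyl-palladium by the cis C6 hydroxyl) builds the butenolide and introduces C12 under conditions mild enough to leave the C6 centre unracemised.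

Step 8
Reactants: 12 (5R)-3-{[tert-butyl(dimethyl)silyl]oxymethyl}-5-[(1E)-2-{[tert-butyl(diphenyl)silyl]oxymethyl}-4-(trimethylsilyl)but-1-en-3-yn-1-yl]furan-2(5H)-one
Product: 13 (5R)-5-[(1E)-2-{[tert-butyl(diphenyl)silyl]oxymethyl}-4-(trimethylsilyl)but-1-en-3-yn-1-yl]-3-(hydroxymethyl)furan-2(5H)-one
Conditions: pyridinium p-toluenesulfonate (0.2 equiv), MeOH, rt
Reagents that add atoms: none
Why: Acid-catalysed methanolysis removes the primary TBS ether far faster than the TBDPS ether and leaves the C-silyl alkyne alone.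

Step 9
Reactants: 13 (5R)-5-[(1E)-2-{[tert-butyl(diphenyl)silyl]oxymethyl}-4-(trimethylsilyl)but-1-en-3-yn-1-yl]-3-(hydroxymethyl)furan-2(5H)-one
Product: 14 (5R)-3-(bromomethyl)-5-[(1E)-2-{[tert-butyl(diphenyl)silyl]oxymethyl}-4-(trimethylsilyl)but-1-en-3-yn-1-yl]furan-2(5H)-one
Conditions: CBr4, PPh3, CH2Cl2, 0 °C
Reagents that add atoms: tetrabromomethane, BrC(Br)(Br)Br
Why: The Appel reaction converts the primary allylic alcohol to the bromide under neutral conditions that do not epimerise the acidic C6–H.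

Step 10
Reactants: 15 2-methylprop-2-en-1-ol
Product: 16 [(2S)-2-methyloxiran-2-yl]methanol
Conditions: Ti(OiPr)4 (5 mol %), L-(+)-diethyl tartrate (6 mol %), cumene hydroperoxide, 4 Å molecular sieves, CH2Cl2, −20 °C
Reagents that add atoms: cumene hydroperoxide, CC(C)(OO)c1ccccc1
Why: Sharpless asymmetric epoxidation with the L-(+)-tartrate gives the (S)-epoxy alcohol (about 95% ee) and thereby sets the future C10; the minor enantiomer is removed as a diastereomer after step 14.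

Step 11
Reactants: 16 [(2S)-2-methyloxiran-2-yl]methanol, 17 vinylmagnesium bromide
Product: 18 (2R)-2-methylpent-4-ene-1,2-diol
Conditions: CH2=CHMgBr (3 equiv), CuI (10 mol %), THF, −30 → 0 °C
Reagents that add atoms: none
Why: Copper-catalysed Grignard opening of the epoxide occurs by SN2 attack at the unsubstituted CH2 (C9), so the quaternary centre is not touched (the descriptor changes only through CIP priorities).

Step 12
Reactants: 18 (2R)-2-methylpent-4-ene-1,2-diol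
Product: 19 (4R)-2,2,4-trimethyl-4-(prop-2-en-1-yl)-1,3-dioxolane
Conditions: 2,2-dimethoxypropane, pyridinium p-toluenesulfonate (cat.), CH2Cl2, rt
Reagents that add atoms: 2,2-dimethoxypropane, COC(C)(C)OC
Why: Acid-catalysed transketalisation ties up the C10 and C1 oxygens together as an acetonide.

Step 13
Reactants: 19 (4R)-2,2,4-trimethyl-4-(prop-2-en-1-yl)-1,3-dioxolane
Product: 21 2-[(4R)-2,2,4-trimethyl-1,3-dioxolan-4-yl]acetaldehyde, via ozonide 20 (not isolated)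
Conditions: O3, CH2Cl2, −78 °C; then PPh3, −78 °C → rt
Reagents that add atoms: ozone, [O-][O+]=O
Why: Ozonolysis with reductive work-up cleaves the terminal alkene to the C8 aldehyde without affecting the acetonide.

Step 14
Reactants: 14 (5R)-3-(bromomethyl)-5-[(1E)-2-{[tert-butyl(diphenyl)silyl]oxymethyl}-4-(trimethylsilyl)but-1-en-3-yn-1-yl]furan-2(5H)-one, 21 2-[(4R)-2,2,4-trimethyl-1,3-dioxolan-4-yl]acetaldehyde
Product: 23 (4R,5R)-5-[(1E)-2-{[tert-butyl(diphenyl)silyl]oxymethyl}-4-(trimethylsilyl)but-1-en-3-yn-1-yl]-4-{(1S)-1-hydroxy-2-[(4R)-2,2,4-trimethyl-1,3-dioxolan-4-yl]ethyl}-3-methylideneoxolan-2-one, via allylzinc bromide 22 (not isolated)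
Conditions: Zn dust (activated, 3 equiv), THF/sat. aq. NH4Cl (4:1), 0 °C → rt; 21 in 1.5-fold excess
Reagents that add atoms: none
Why: In this Barbier-type carbonyl allylation the allylzinc adds through its γ-carbon (C7) in a chair Zimmerman–Traxler transition state, so the ring-locked allyl geometry gives the 7,8-anti adduct (C8 S) and attack anti to the C6 side chain gives the trans-lactone (C7 R) while the exo-methylene lactone forms directly; minor diastereomers are removed by chromatography.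

Step 15
Reactants: 23 (4R,5R)-5-[(1E)-2-{[tert-butyl(diphenyl)silyl]oxymethyl}-4-(trimethylsilyl)but-1-en-3-yn-1-yl]-4-{(1S)-1-hydroxy-2-[(4R)-2,2,4-trimethyl-1,3-dioxolan-4-yl]ethyl}-3-methylideneoxolan-2-one, 24 (2E)-2-methylbut-2-enoyl chloride
Product: 25 (1S)-1-{(2R,3R)-2-[(1E)-2-{[tert-butyl(diphenyl)silyl]oxymethyl}-4-(trimethylsilyl)but-1-en-3-yn-1-yl]-4-methylidene-5-oxooxolan-3-yl}-2-[(4R)-2,2,4-trimethyl-1,3-dioxolan-4-yl]ethyl (2E)-2-methylbut-2-enoate
Conditions: pyridine, 4-(dimethylamino)pyridine (cat.), CH2Cl2, 0 °C → rt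
Reagents that add atoms: none
Why: Nucleophile-catalysed acylation of the only free hydroxyl installs the tiglate with retention at C8, and pyridine is too weak a base to deconjugate the acid chloride.

Step 16
Reactants: 25 (1S)-1-{(2R,3R)-2-[(1E)-2-{[tert-butyl(diphenyl)silyl]oxymethyl}-4-(trimethylsilyl)but-1-en-3-yn-1-yl]-4-methylidene-5-oxooxolan-3-yl}-2-[(4R)-2,2,4-trimethyl-1,3-dioxolan-4-yl]ethyl (2E)-2-methylbut-2-enoate
Product: 26 (1S)-1-{(2R,3R)-2-[(1E)-2-{[tert-butyl(diphenyl)silyl]oxymethyl}-4-iodobut-1-en-3-yn-1-yl]-4-methylidene-5-oxooxolan-3-yl}-2-[(4R)-2,2,4-trimethyl-1,3-dioxolan-4-yl]ethyl (2E)-2-methylbut-2-enoate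
Conditions: N-iodosuccinimide (1.2 equiv), AgNO3 (10 mol %), acetone, rt, dark
Reagents that add atoms: N-iodosuccinimide, O=C1CCC(=O)N1I
Why: Silver-catalysed iododesilylation turns the C-silyl alkyne directly into the 1-iodoalkyne without touching silyl ethers, esters or the acetonide.

Step 17
Reactants: 26 (1S)-1-{(2R,3R)-2-[(1E)-2-{[tert-butyl(diphenyl)silyl]oxymethyl}-4-iodobut-1-en-3-yn-1-yl]-4-methylidene-5-oxooxolan-3-yl}-2-[(4R)-2,2,4-trimethyl-1,3-dioxolan-4-yl]ethyl (2E)-2-methylbut-2-enoate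
Product: 27 (1S,3R)-1-{(2R,3R)-2-[(1E)-2-{[tert-butyl(diphenyl)silyl]oxymethyl}-4-iodobut-1-en-3-yn-1-yl]-4-methylidene-5-oxooxolan-3-yl}-3,4-dihydroxy-3-methylbutyl (2E)-2-methylbut-2-enoate
Conditions: AcOH/THF/H2O (3:1:1), 45 °C
Reagents that add atoms: none
Why: Mild acid hydrolysis cleaves the acetonide, while the TBDPS ether, tiglate, iodoalkyne and α-methylene lactone are stable to aqueous acetic acid.

Step 18
Reactants: 27 (1S,3R)-1-{(2R,3R)-2-[(1E)-2-{[tert-butyl(diphenyl)silyl]oxymethyl}-4-iodobut-1-en-3-yn-1-yl]-4-methylidene-5-oxooxolan-3-yl}-3,4-dihydroxy-3-methylbutyl (2E)-2-methylbut-2-enoate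
Product: 28 (1S,3R)-1-{(2R,3R)-2-[(1E)-2-{[tert-butyl(diphenyl)silyl]oxymethyl}-4-iodobut-1-en-3-yn-1-yl]-4-methylidene-5-oxooxolan-3-yl}-3-hydroxy-3-methyl-4-oxobutyl (2E)-2-methylbut-2-enoate
Conditions: SO3·pyridine, DMSO, iPr2NEt, CH2Cl2, 0 °C
Reagents that add atoms: none
Why: Parikh–Doering oxidation takes the primary alcohol to the aldehyde without glycol cleavage, the tertiary C10 hydroxyl cannot be oxidised, and the α-carbon is quaternary so nothing can epimerise.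

Step 19
Reactants: 28 (1S,3R)-1-{(2R,3R)-2-[(1E)-2-{[tert-butyl(diphenyl)silyl]oxymethyl}-4-iodobut-1-en-3-yn-1-yl]-4-methylidene-5-oxooxolan-3-yl}-3-hydroxy-3-methyl-4-oxobutyl (2E)-2-methylbut-2-enoate
Product: 30 (6R,7R,8S,10R)-15-[tert-butyl(diphenyl)silyl]oxy-1,10-dihydroxy-8-[(2E)-2-methylbut-2-enoyl]oxygermacra-4,11(13)-dien-2-yn-12,6-olide (C3 and C6 cis on C4=C5; C1 epimers), via alkynylchromium dichloride 29 (not isolated)
Conditions: CrCl2 (8 equiv), NiCl2 (5 mol %), degassed THF, rt, slow addition of 28 (final 0.002 M)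
Reagents that add atoms: none
Why: Intramolecular Nozaki–Hiyama–Kishi alkynylation adds the alkynylchromium chemoselectively to the aldehyde under neutral conditions that spare the α-methylene lactone and both esters, closing the ten-membered ring; the new C1 carbinol is an inconsequential epimer mixture.

Step 20
Reactants: 30 (6R,7R,8S,10R)-15-[tert-butyl(diphenyl)silyl]oxy-1,10-dihydroxy-8-[(2E)-2-methylbut-2-enoyl]oxygermacra-4,11(13)-dien-2-yn-12,6-olide
Product: 31 (6R,7R,8S,10R)-15-[tert-butyl(diphenyl)silyl]oxy-10-hydroxy-8-[(2E)-2-methylbut-2-enoyl]oxy-1-oxogermacra-4,11(13)-dien-2-yn-12,6-olide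
Conditions: 2-iodoxybenzoic acid, DMSO, rt
Reagents that add atoms: none
Why: IBX oxidises the secondary propargylic alcohol of the 1,2-diol to the ynone without C–C cleavage and removes the C1 stereocentre.

Step 21
Reactants: 31 (6R,7R,8S,10R)-15-[tert-butyl(diphenyl)silyl]oxy-10-hydroxy-8-[(2E)-2-methylbut-2-enoyl]oxy-1-oxogermacra-4,11(13)-dien-2-yn-12,6-olide
Product: 32 15-O-[tert-butyl(diphenyl)silyl]lychnophorolide B
Conditions: Ph3PAuCl (5 mol %), AgOSO2CF3 (5 mol %), toluene, rt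
Reagents that add atoms: none
Why: Gold-catalysed 5-endo-dig cyclisation (an intramolecular oxa-Michael addition of the C10 hydroxyl to C3 of the activated ynone) forms the 3(2H)-furanone, with C10 (R) carried over unchanged.

Step 22
Reactants: 32 15-O-[tert-butyl(diphenyl)silyl]lychnophorolide B
Product: 33 lychnophorolide B
Conditions: HF·pyridine, pyridine, THF, 0 °C → rt
Reagents that add atoms: none
Why: Buffered fluoride desilylation frees the C15 allylic alcohol without harming the α-methylene lactone, furanone or tiglate.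

**Compound list**
1 | but-2-yne-1,4-diol | OCC#CCO | starting material
2 | 4-[tert-butyl(diphenyl)silyl]oxybut-2-yn-1-ol | OCC#CCO[Si](c1ccccc1)(c1ccccc1)C(C)(C)C | intermediate
3 | cyclic vinylalanate from 2: sodium 2,2-bis(2-methoxyethoxy)-3-{[tert-butyl(diphenyl)silyl]oxymethyl}-2,5-dihydro-1,2-oxaaluminol-2-uide | [Na+].COCCO[Al-]1(OCCOC)OCC=C1CO[Si](c1ccccc1)(c1ccccc1)C(C)(C)C | intermediate (not isolated)
4 | (Z)-4-[tert-butyl(diphenyl)silyl]oxy-3-iodobut-2-en-1-ol | OC/C=C(/CO[Si](c1ccccc1)(c1ccccc1)C(C)(C)C)I | intermediate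
5 | ethynyl(trimethyl)silane | C#C[Si](C)(C)C | starting material
6 | (E)-3-{[tert-butyl(diphenyl)silyl]oxymethyl}-5-(trimethylsilyl)pent-2-en-4-yn-1-ol | OC/C=C(/CO[Si](c1ccccc1)(c1ccccc1)C(C)(C)C)C#C[Si](C)(C)C | intermediate
7 | (E)-3-{[tert-butyl(diphenyl)silyl]oxymethyl}-5-(trimethylsilyl)pent-2-en-4-ynal | O=C/C=C(/CO[Si](c1ccccc1)(c1ccccc1)C(C)(C)C)C#C[Si](C)(C)C | intermediate
8 | tert-butyl(dimethyl)(prop-2-yn-1-yloxy)silane | C#CCO[Si](C)(C)C(C)(C)C | starting material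
9 | (4R,5E)-1-[tert-butyl(dimethyl)silyl]oxy-6-{[tert-butyl(diphenyl)silyl]oxymethyl}-8-(trimethylsilyl)octa-5-en-2,7-diyn-4-ol | O[C@H](/C=C(/CO[Si](c1ccccc1)(c1ccccc1)C(C)(C)C)C#C[Si](C)(C)C)C#CCO[Si](C)(C)C(C)(C)C | intermediate
10 | cyclic vinylalanate from 9 (sodium 1,2-oxaaluminol-2-uide with the C6 side chain at C5 and CH2OTBS at C3) | [Na+].COCCO[Al-]1(OCCOC)O[C@H](/C=C(/CO[Si](c2ccccc2)(c2ccccc2)C(C)(C)C)C#C[Si](C)(C)C)C=C1CO[Si](C)(C)C(C)(C)C | intermediate (not isolated)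
11 | (2Z,4R,5E)-1-[tert-butyl(dimethyl)silyl]oxy-6-{[tert-butyl(diphenyl)silyl]oxymethyl}-2-iodo-8-(trimethylsilyl)octa-2,5-dien-7-yn-4-ol | O[C@H](/C=C(/CO[Si](c1ccccc1)(c1ccccc1)C(C)(C)C)C#C[Si](C)(C)C)/C=C(/CO[Si](C)(C)C(C)(C)C)I | intermediate
12 | (5R)-3-{[tert-butyl(dimethyl)silyl]oxymethyl}-5-[(1E)-2-{[tert-butyl(diphenyl)silyl]oxymethyl}-4-(trimethylsilyl)but-1-en-3-yn-1-yl]furan-2(5H)-one | O=C1O[C@H](/C=C(/CO[Si](c2ccccc2)(c2ccccc2)C(C)(C)C)C#C[Si](C)(C)C)C=C1CO[Si](C)(C)C(C)(C)C | intermediate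
13 | (5R)-5-[(1E)-2-{[tert-butyl(diphenyl)silyl]oxymethyl}-4-(trimethylsilyl)but-1-en-3-yn-1-yl]-3-(hydroxymethyl)furan-2(5H)-one | O=C1O[C@H](/C=C(/CO[Si](c2ccccc2)(c2ccccc2)C(C)(C)C)C#C[Si](C)(C)C)C=C1CO | intermediate
14 | (5R)-3-(bromomethyl)-5-[(1E)-2-{[tert-butyl(diphenyl)silyl]oxymethyl}-4-(trimethylsilyl)but-1-en-3-yn-1-yl]furan-2(5H)-one (fragment A) | O=C1O[C@H](/C=C(/CO[Si](c2ccccc2)(c2ccccc2)C(C)(C)C)C#C[Si](C)(C)C)C=C1CBr | intermediate
15 | 2-methylprop-2-en-1-ol | C=C(C)CO | starting material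
16 | [(2S)-2-methyloxiran-2-yl]methanol | C[C@]1(CO)CO1 | intermediate
17 | vinylmagnesium bromide | C=C[Mg]Br | starting material
18 | (2R)-2-methylpent-4-ene-1,2-diol | C=CC[C@@](C)(O)CO | intermediate
19 | (4R)-2,2,4-trimethyl-4-(prop-2-en-1-yl)-1,3-dioxolane | C=CC[C@]1(C)COC(C)(C)O1 | intermediate
20 | ozonide of 19: (4R)-2,2,4-trimethyl-4-(1,2,4-trioxolan-3-ylmethyl)-1,3-dioxolane (trioxolane carbon as epimer mixture) | C1(OOCO1)C[C@]2(C)COC(C)(C)O2 | intermediate (not isolated)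
21 | 2-[(4R)-2,2,4-trimethyl-1,3-dioxolan-4-yl]acetaldehyde (fragment B) | O=CC[C@]1(C)COC(C)(C)O1 | intermediate
22 | allylzinc bromide from 14: bromo{[(5R)-2-oxo-5-(side chain)-2,5-dihydrofuran-3-yl]methyl}zinc | O=C1O[C@H](/C=C(/CO[Si](c2ccccc2)(c2ccccc2)C(C)(C)C)C#C[Si](C)(C)C)C=C1C[Zn]Br | intermediate (not isolated)
23 | (4R,5R)-5-[(1E)-2-{[tert-butyl(diphenyl)silyl]oxymethyl}-4-(trimethylsilyl)but-1-en-3-yn-1-yl]-4-{(1S)-1-hydroxy-2-[(4R)-2,2,4-trimethyl-1,3-dioxolan-4-yl]ethyl}-3-methylideneoxolan-2-one | C=C1C(=O)O[C@H](/C=C(/CO[Si](c2ccccc2)(c2ccccc2)C(C)(C)C)C#C[Si](C)(C)C)[C@H]1[C@@H](O)C[C@]1(C)COC(C)(C)O1 | intermediate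
24 | (2E)-2-methylbut-2-enoyl chloride (tigloyl chloride) | C/C=C(\C)C(=O)Cl | starting material
25 | (1S)-1-{(2R,3R)-2-[(1E)-2-{[tert-butyl(diphenyl)silyl]oxymethyl}-4-(trimethylsilyl)but-1-en-3-yn-1-yl]-4-methylidene-5-oxooxolan-3-yl}-2-[(4R)-2,2,4-trimethyl-1,3-dioxolan-4-yl]ethyl (2E)-2-methylbut-2-enoate | C=C1C(=O)O[C@H](/C=C(/CO[Si](c2ccccc2)(c2ccccc2)C(C)(C)C)C#C[Si](C)(C)C)[C@H]1[C@@H](OC(=O)/C(C)=C/C)C[C@]1(C)COC(C)(C)O1 | intermediate
26 | iodoalkyne analogue of 25 (C≡C–I in place of C≡C–SiMe3) | C=C1C(=O)O[C@H](/C=C(/CO[Si](c2ccccc2)(c2ccccc2)C(C)(C)C)C#CI)[C@H]1[C@@H](OC(=O)/C(C)=C/C)C[C@]1(C)COC(C)(C)O1 | intermediate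
27 | (1S,3R)-1-{(2R,3R)-2-[(1E)-2-{[tert-butyl(diphenyl)silyl]oxymethyl}-4-iodobut-1-en-3-yn-1-yl]-4-methylidene-5-oxooxolan-3-yl}-3,4-dihydroxy-3-methylbutyl (2E)-2-methylbut-2-enoate | C=C1C(=O)O[C@H](/C=C(/CO[Si](c2ccccc2)(c2ccccc2)C(C)(C)C)C#CI)[C@H]1[C@@H](OC(=O)/C(C)=C/C)C[C@@](C)(O)CO | intermediate
28 | (1S,3R)-1-{(2R,3R)-2-[(1E)-2-{[tert-butyl(diphenyl)silyl]oxymethyl}-4-iodobut-1-en-3-yn-1-yl]-4-methylidene-5-oxooxolan-3-yl}-3-hydroxy-3-methyl-4-oxobutyl (2E)-2-methylbut-2-enoate | C=C1C(=O)O[C@H](/C=C(/CO[Si](c2ccccc2)(c2ccccc2)C(C)(C)C)C#CI)[C@H]1[C@@H](OC(=O)/C(C)=C/C)C[C@@](C)(O)C=O | intermediate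
29 | alkynylchromium dichloride from 28 (C≡C–CrCl2 in place of C≡C–I) | C=C1C(=O)O[C@H](/C=C(/CO[Si](c2ccccc2)(c2ccccc2)C(C)(C)C)C#C[Cr](Cl)Cl)[C@H]1[C@@H](OC(=O)/C(C)=C/C)C[C@@](C)(O)C=O | intermediate (not isolated)
30 | (6R,7R,8S,10R)-15-[tert-butyl(diphenyl)silyl]oxy-1,10-dihydroxy-8-[(2E)-2-methylbut-2-enoyl]oxygermacra-4,11(13)-dien-2-yn-12,6-olide (C1 epimers) | C=C1C(=O)O[C@@H]2/C=C(/CO[Si](c3ccccc3)(c3ccccc3)C(C)(C)C)C#CC(O)[C@@](C)(C[C@H](OC(=O)/C(C)=C/C)[C@@H]12)O | intermediate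
31 | (6R,7R,8S,10R)-15-[tert-butyl(diphenyl)silyl]oxy-10-hydroxy-8-[(2E)-2-methylbut-2-enoyl]oxy-1-oxogermacra-4,11(13)-dien-2-yn-12,6-olide | C=C1C(=O)O[C@@H]2/C=C(/CO[Si](c3ccccc3)(c3ccccc3)C(C)(C)C)C#CC(=O)[C@@](C)(C[C@H](OC(=O)/C(C)=C/C)[C@@H]12)O | intermediate
32 | 15-O-[tert-butyl(diphenyl)silyl]lychnophorolide B | C=C1C(=O)O[C@@H]2/C=C(/CO[Si](c4ccccc4)(c4ccccc4)C(C)(C)C)C3=CC(=O)[C@@](C)(C[C@H](OC(=O)/C(C)=C/C)[C@@H]12)O3 | intermediate
33 | lychnophorolide B | C=C1C(=O)O[C@@H]2/C=C(/CO)C3=CC(=O)[C@@](C)(C[C@H](OC(=O)/C(C)=C/C)[C@@H]12)O3 | target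

**Step count and risks**
Total: 22 steps. Longest linear sequence: 18 steps (steps 1–9 to fragment A, then steps 14–22); fragment B takes 4 steps (10–13).

Most likely to fail:

1. Step 19 (chromium-mediated closure of a strained ten-membered enyne ring). Fallback: reverse the order of the two carbonyl additions, so that C1–C2 is made between fragments and the ring is closed at C7–C8 by an intramolecular allylation. It sets out from 12 (with 18) and comes back at 32. Butenolide 12 is iododesilylated (N-iodosuccinimide, cat. AgNO3) to the TBS-protected iodoalkyne butenolide F1. Diol 18 is oxidised (SO3·pyridine, DMSO, iPr2NEt) to (2R)-2-hydroxy-2-methylpent-4-enal F2. Intermolecular CrCl2/cat. NiCl2 coupling of these two gives the open-chain propargylic diol F3. IBX then gives the hydroxy ynone F4, and Ph3PAuCl/AgOSO2CF3 the open-chain furanone F5. Pyridinium p-toluenesulfonate in MeOH frees the primary alcohol F6, and CBr4/PPh3 gives the bromomethyl butenolide F7. OsO4 (cat.)/NaIO4/2,6-lutidine cleaves the terminal vinyl group, the only electron-rich alkene, to the C8 aldehyde F8. Zn (or CrCl2) at high dilution closes the carbocycle with the same ring-locked allyl geometry to give the macrocyclic C8 alcohol F9, which is acylated with 24 as in step 15 to give 32.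

2. Step 14 (diastereocontrol at C8 in the Barbier union). Fallback: make the union stereoconvergent by inversion. It sets out from 14 (with 21) and comes back at 25. If the addition gives a substantial amount of the C8 epimer of the adduct F10, that epimer is separated and esterified under Mitsunobu conditions (tiglic acid, PPh3, diisopropyl azodicarboxylate, THF, 0 °C) with inversion at C8, giving 25 directly. The correct epimer 23 goes through step 15 as planned.

3. Step 5 (catalytic asymmetric alkynylation of a hindered Z-enal; sense and level of induction). Fallback: set C6 by reduction instead of addition. It sets out from 7 (with 8) and comes back at 9. The lithium acetylide of 8 (n-BuLi, THF, −78 °C) adds to 7 to give the racemic carbinol F11. Dess–Martin oxidation gives the cross-conjugated alkenyl alkynyl ketone F12. This is reduced with a Corey–Bakshi–Shibata oxazaborolidine and catecholborane at −78 °C (catalyst antipode chosen by Mosher analysis to give the 4R alcohol) to 9.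

**Further compounds**
F1 | step 19 | (5R)-3-{[tert-butyl(dimethyl)silyl]oxymethyl}-5-[(1E)-2-{[tert-butyl(diphenyl)silyl]oxymethyl}-4-iodobut-1-en-3-yn-1-yl]furan-2(5H)-one | O=C1O[C@H](/C=C(/CO[Si](c2ccccc2)(c2ccccc2)C(C)(C)C)C#CI)C=C1CO[Si](C)(C)C(C)(C)C
F2 | step 19 | (2R)-2-hydroxy-2-methylpent-4-enal | C=CC[C@@](C)(O)C=O
F3 | step 19 | open-chain propargylic diol from F1 and F2 (C1 epimers; C10 R) | O=C1O[C@H](/C=C(/CO[Si](c2ccccc2)(c2ccccc2)C(C)(C)C)C#CC(O)[C@](C)(O)CC=C)C=C1CO[Si](C)(C)C(C)(C)C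
F4 | step 19 | open-chain α'-hydroxy ynone (C1 ketone of F3) | O=C1O[C@H](/C=C(/CO[Si](c2ccccc2)(c2ccccc2)C(C)(C)C)C#CC(=O)[C@](C)(O)CC=C)C=C1CO[Si](C)(C)C(C)(C)C
F5 | step 19 | open-chain furanone: 12 with the C≡C–SiMe3 group replaced by a (5R)-5-methyl-4-oxo-5-(prop-2-en-1-yl)-4,5-dihydrofuran-2-yl ring | O=C1O[C@H](/C=C(/CO[Si](c2ccccc2)(c2ccccc2)C(C)(C)C)C2=CC(=O)[C@@](C)(CC=C)O2)C=C1CO[Si](C)(C)C(C)(C)C
F6 | step 19 | primary alcohol from F5 (3-hydroxymethyl butenolide) | O=C1O[C@H](/C=C(/CO[Si](c2ccccc2)(c2ccccc2)C(C)(C)C)C2=CC(=O)[C@@](C)(CC=C)O2)C=C1CO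
F7 | step 19 | allylic bromide from F6 (3-bromomethyl butenolide) | O=C1O[C@H](/C=C(/CO[Si](c2ccccc2)(c2ccccc2)C(C)(C)C)C2=CC(=O)[C@@](C)(CC=C)O2)C=C1CBr
F8 | step 19 | C8 aldehyde from F7 (2-oxoethyl group on C10) | O=C1O[C@H](/C=C(/CO[Si](c2ccccc2)(c2ccccc2)C(C)(C)C)C2=CC(=O)[C@@](C)(CC=O)O2)C=C1CBr
F9 | step 19 | 8-O-detigloyl-15-O-[tert-butyl(diphenyl)silyl]lychnophorolide B (free C8 hydroxyl) | C=C1C(=O)O[C@@H]2/C=C(/CO[Si](c4ccccc4)(c4ccccc4)C(C)(C)C)C3=CC(=O)[C@@](C)(C[C@H](O)[C@@H]12)O3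
F10 | step 14 | C8 epimer of 23 [(1R)-1-hydroxy side chain] | C=C1C(=O)O[C@H](/C=C(/CO[Si](c2ccccc2)(c2ccccc2)C(C)(C)C)C#C[Si](C)(C)C)[C@H]1[C@H](O)C[C@]1(C)COC(C)(C)O1
F11 | step 5 | racemic 9 [(5E)-1-[tert-butyl(dimethyl)silyl]oxy-6-{[tert-butyl(diphenyl)silyl]oxymethyl}-8-(trimethylsilyl)octa-5-en-2,7-diyn-4-ol] | OC(/C=C(/CO[Si](c1ccccc1)(c1ccccc1)C(C)(C)C)C#C[Si](C)(C)C)C#CCO[Si](C)(C)C(C)(C)C
F12 | step 5 | (5E)-1-[tert-butyl(dimethyl)silyl]oxy-6-{[tert-butyl(diphenyl)silyl]oxymethyl}-8-(trimethylsilyl)octa-5-en-2,7-diyn-4-one | O=C(/C=C(/CO[Si](c1ccccc1)(c1ccccc1)C(C)(C)C)C#C[Si](C)(C)C)C#CCO[Si](C)(C)C(C)(C)C
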